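**Plan**

1. Retrosynthesis: the side chain is cut at C13–C14/C12–C13 (CBS reduction of a C14 enone; Felkin aldol of a C12 aldehyde), C18 and the 9‑OH are taken off a C10 ketone, the cyclopentene is cut at C2–C3 and C4–C5 (this removes propyne and leaves a cyclopropane C1–C2–C5 fused to a cycloheptanone), and C7–C11 is cut by a Claisen disconnection.
2. Forward: cyclohepta‑1,3‑diene → (R)‑4‑hydroxycyclohept‑2‑enone → cyclopropyl ketone → ketal Claisen (C7, C11) → samarium radical‑relay (3+2) with propyne (cyclopentene ring) → C6 reduction → C10 ketone (ring‑fusion epimerisation, 9‑hydroxylation, methylenation) → side chain → deprotection.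
3. Enabling feature: the C6 oxygen sits next to ring‑fusion carbon C5. As a ketone it lets the C2–C5 bond of a ring‑fused cyclopropane open to a C2 radical and a C5 enolate, between which propyne is inserted, so the five‑membered ring arises from the three‑membered one.
4. Stereochemistry: the C10 carbinol (catalytic desymmetrisation, later destroyed) directs the cyclopropane and hence C5; (R,Z)‑pent‑3‑en‑2‑ol sets C7 and C11 by chirality transfer; C6 and C9 are substrate‑controlled; C1 is set thermodynamically; C12 by Felkin control; C14 by the CBS catalyst.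

Key step: step 10

Remark on locants: target numbering is used throughout. C1 and C5 are the ring‑fusion carbons, C2–C3=C4(C20) complete the cyclopentene, C6 is a carbinol, C7 bears the side chain, C8 is CH2, C9 is a carbinol, C10 bears the methylidene C18, and the side chain is C11(C19)–C12(OAc)–C13–C14(OH)–C15(=C16)C17. β is the face of the seven‑membered ring that carries the C7 side chain in the target, α the other face. The target is (1S,5R,6S,7R,9S,11S,12S,14R): 6‑OH β, 9‑OH α, H‑5 β, H‑1 α.

Assumption: 9‑O‑acetylcupreine is taken to give the (R)‑alcohol 3 from 2; if its sense is opposite, the pseudoenantiomeric 9‑O‑acetylcupreidine is used and nothing else changes.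

**Route**

Step 1
Reactants: 1 cyclohepta‑1,3‑diene
Product: 2 6,7‑dioxabicyclo[3.2.2]non‑8‑ene (meso endoperoxide)
Conditions: O2, tetraphenylporphyrin (cat.), visible light, CH2Cl2, 0 °C
Reagents that add atoms: dioxygen, O=O
Why: Singlet‑oxygen (4+2) photooxygenation of a cyclic 1,3‑diene gives the bridged endoperoxide, which is meso because both new C–O bonds lie on one face.

Step 2
Reactants: 2 endoperoxide
Product: 3 (R)‑4‑hydroxycyclohept‑2‑en‑1‑one (C6 ketone, C5=C1 alkene, 10β‑OH)
Conditions: 9‑O‑acetylcupreine (5 mol%), CH2Cl2, rt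
Reagents that add atoms: none
Why: Kornblum–DeLaMare rearrangement under chiral Brønsted‑base catalysis: the cinchona base removes one of the two enantiotopic bridgehead hydrogens with O–O cleavage, which should give the γ‑hydroxy enone and set the C10 carbinol centre.

Step 3
Reactants: 3 hydroxy enone
Product: 4 (R)‑4‑[(tert‑butyldimethylsilyl)oxy]cyclohept‑2‑en‑1‑one
Conditions: TBSCl, imidazole, DMF, 0 °C to rt
Reagents that add atoms: tert‑butyldimethylsilyl chloride, CC(C)(C)[Si](C)(C)Cl
Why: Standard silylation of a secondary alcohol; unlike a benzyl‑type ether, the silyl ether offers no easily abstracted hydrogen to the radicals of step 10.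

Step 4
Reactants: 4 silyloxy enone
Product: 5 6‑[(tert‑butyldimethylsilyl)oxy]bicyclo[5.1.0]octan‑2‑one, cyclopropane trans to the silyloxy group (C6 ketone, cyclopropane C1–C2–C5 on the α face, 10β‑OTBS)
Conditions: Me3S(O)I, NaH, DMSO, rt
Reagents that add atoms: trimethylsulfoxonium iodide, C[S+](C)(C)=O.[I-]
Why: Corey–Chaykovsky cyclopropanation: conjugate addition of the sulfoxonium ylide at C1 anti to the adjacent 10β‑silyloxy group and 3‑exo‑tet closure onto C5 should place the cyclopropane on the α face, setting C1 and C5.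

Step 5
Reactants: 5 cyclopropyl ketone
Product: 6 2,2‑dimethyl ketal of 5
Conditions: HC(OMe)3, MeOH, PPTS (cat.), rt
Reagents that add atoms: trimethyl orthoformate, COC(OC)OC
Why: Acid‑catalysed ketalisation with orthoformate as water scavenger prepares the ketone for ketal exchange; no stereocentre is touched.

Step 6
Reactants: 7 (R)‑but‑3‑yn‑2‑ol
Product: 8 (R)‑pent‑3‑yn‑2‑ol
Conditions: n‑BuLi (2.1 equiv), THF, −78 to 0 °C; MeI
Reagents that add atoms: iodomethane, CI
Why: Double deprotonation gives the alkoxide–acetylide, which is alkylated at the more nucleophilic acetylide carbon; the carbinol centre is not involved.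

Step 7
Reactants: 8 (R)‑pent‑3‑yn‑2‑ol
Product: 9 (R,Z)‑pent‑3‑en‑2‑ol
Conditions: H2 (1 atm), Pd/CaCO3 poisoned with Pb(OAc)2, quinoline, pentane, rt
Reagents that add atoms: none
Why: Semihydrogenation over poisoned palladium adds hydrogen syn and stops at the (Z)‑alkene.

Step 8
Reactants: 6 dimethyl ketal; 9 (R,Z)‑pent‑3‑en‑2‑ol
Product: 11 3‑[(2R,3E)‑pent‑3‑en‑2‑yl] derivative of 5 (substituent on C7, β, 7R; C11 as in the target), via allyl enol ether 10 (not isolated)
Conditions: 9 (2 equiv), propionic acid (cat.), xylene, 135 °C, MeOH distilled off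
Reagents that add atoms: none
Why: Ketal exchange and loss of methanol give enol ether 10, which can form only toward C7, and its Claisen rearrangement through a chair transition state (carbinol methyl equatorial, (Z)‑methyl axial) on the β face, away from the cyclopropane CH2, should set C7 and C11 by chirality transfer and leave an (E)‑alkene.

Step 9
Reactants: 11 Claisen ketone
Product: 13 3‑[(2S)‑1,1‑dimethoxypropan‑2‑yl] analogue (C12 dimethyl acetal), via aldehyde 12 (not isolated)
Conditions: O3, CH2Cl2/MeOH, −78 °C; Me2S; then HC(OMe)3, CeCl3·7H2O (cat.), MeOH, rt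
Reagents that add atoms: ozone, [O-][O+]=O; trimethyl orthoformate, COC(OC)OC
Why: Ozonolysis cleaves the only C=C bond, and CeCl3‑catalysed acetalisation, which is selective for aldehydes over hindered ketones, masks C12 before the samarium step without isolating the epimerisable aldehyde.

Step 10
Reactants: 13 cyclopropyl ketone acetal; 14 propyne
Product: 15 cis‑fused hydroazulenone: 6‑oxo, Δ3, 4‑methyl, H‑1 β, H‑5 β, 10β‑OTBS, 7β‑[(2S)‑1,1‑dimethoxypropan‑2‑yl]
Conditions: SmI2 (20 mol%), Sm powder (20 mol%), 14 (5 equiv, THF solution), THF, 55 °C, sealed tube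
Reagents that add atoms: none
Why: SmI2 reduces the C6 ketone to a ketyl, whose cyclopropylcarbinyl fragmentation cleaves the exocyclic C2–C5 bond to a trivalent samarium enolate (C5=C6) and a primary C2 radical; this adds to the terminal carbon of propyne (new C2–C3 bond), and the C4 vinyl radical closes on the enolate carbon C5 by 5‑exo‑trig attack (new C4–C5 bond), giving a ketyl that returns its electron to trivalent samarium. The closest known reaction type is the SmI2‑catalysed radical‑relay formal (3+2) coupling of bicyclic alkyl cyclopropyl ketones with alkynes. The only new stereocentre, C5, is fixed by the three‑atom tether: the vinyl radical can reach only the α face on which C2 sits, so the ring fusion is cis at this stage, and C1, C7, C10 and C11 are untouched under the neutral conditions. The methyl ends on C4 and the hydrogen on C3 because the radical attacks the unsubstituted alkyne carbon, and the C2–C5 bond (not C1–C5) breaks because it overlaps best with the ketyl orbital in the bicyclo[5.1.0] frame. Ring opening is reversible, so slow trapping by the unactivated alkyne is bridged by excess propyne, and the fast cyclisation of the vinyl radical should outrun hydrogen abstraction.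

Step 11
Reactants: 15 hydroazulenone
Product: 16 6β‑alcohol of 15
Conditions: LiBH(s‑Bu)3, THF, −78 °C
Reagents that add atoms: none
Why: Ketone reduction with a bulky trialkylborohydride, which should attack C6 from the α face, anti to the branched β‑substituent on C7, giving the 6β‑alcohol cis to the side chain.

Step 12
Reactants: 16 6β‑alcohol
Product: 17 6β‑(4‑methoxybenzyl) ether
Conditions: KN(SiMe3)2, THF, 0 °C; 4‑methoxybenzyl chloride, Bu4NI (cat.), 0 °C to rt
Reagents that add atoms: 4‑methoxybenzyl chloride, COc1ccc(CCl)cc1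
Why: Williamson etherification of the potassium alkoxide installs a group that survives fluoride, base and Lewis acid and is removed oxidatively near the end.

Step 13
Reactants: 17 ether
Product: 18 10β‑alcohol
Conditions: Bu4NF, THF, rt
Reagents that add atoms: none
Why: Fluoride cleaves the only silyl ether; acetal and benzyl‑type ether are inert.

Step 14
Reactants: 18 10β‑alcohol
Product: 20 trans‑fused 10‑ketone (H‑1 α, H‑5 β), via cis‑fused 10‑ketone 19 (not isolated)
Conditions: Dess–Martin periodinane, NaHCO3, CH2Cl2, rt; then DBU, toluene, rt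
Reagents that add atoms: none
Why: Dess–Martin oxidation gives ketone 19, and base‑mediated enolisation toward C1 should equilibrate the ring fusion to the trans isomer, the arrangement generally preferred for hydroazulenones with the carbonyl in the seven‑membered ring next to the fusion; C5 is not acidic here.

Step 15
Reactants: 20 trans‑fused ketone
Product: 22 9α‑[(tert‑butyldimethylsilyl)oxy] 10‑ketone, via potassium 9α‑alkoxide 21 (not isolated)
Conditions: KN(SiMe3)2, THF, −78 °C; 3‑phenyl‑2‑(phenylsulfonyl)oxaziridine; then TBSCl, −78 to 0 °C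
Reagents that add atoms: 3‑phenyl‑2‑(phenylsulfonyl)oxaziridine, O1N(S(=O)(=O)c2ccccc2)C1c1ccccc1; tert‑butyldimethylsilyl chloride, CC(C)(C)[Si](C)(C)Cl
Why: Kinetic deprotonation at the C9 methylene (not the C1 methine), enolate oxidation by the N‑sulfonyloxaziridine from the α face, opposite C2, the 6β‑ether and the C7 side chain, and silylation of the alkoxide in the same flask should give the 9α‑silyloxy ketone.

Step 16
Reactants: 22 silyloxy ketone
Product: 23 10(18)‑methylidene compound
Conditions: Ph3PCH3Br, KOtBu, THF, 0 to 45 °C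
Reagents that add atoms: methyltriphenylphosphonium bromide, C[P+](c1ccccc1)(c1ccccc1)c1ccccc1.[Br-]
Why: Wittig methylenation with the non‑stabilised ylide; C1 already has its thermodynamic configuration and the hindered C9–H next to the silyloxy group should not epimerise.

Step 17
Reactants: 23 acetal
Product: 24 C12 aldehyde
Conditions: PPTS (cat.), acetone/H2O (10:1), 45 °C
Reagents that add atoms: water, O
Why: Mild acid‑catalysed hydrolysis of the dimethyl acetal releases the aldehyde while the silyl and 4‑methoxybenzyl ethers remain.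

Step 18
Reactants: 25 3‑methylbut‑3‑en‑2‑one
Product: 26 3‑methyl‑2‑(trimethylsilyloxy)buta‑1,3‑diene
Conditions: LiN(iPr)2, THF, −78 °C; Me3SiCl
Reagents that add atoms: chlorotrimethylsilane, C[Si](C)(C)Cl
Why: Kinetic deprotonation of the methyl ketone at its only α‑position and O‑silylation give the enol silane.

Step 19
Reactants: 24 aldehyde; 26 enol silane
Product: 27 (12S)‑12‑hydroxy‑14‑oxo enone (β‑hydroxy ketone)
Conditions: BF3·OEt2, CH2Cl2, −78 °C
Reagents that add atoms: none
Why: Mukaiyama aldol addition through an open transition state should follow the Felkin–Anh model for the α‑methyl aldehyde, with the ring as the large group, giving the 11,12‑syn alcohol, i.e. C12 (S).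

Step 20
Reactants: 27 aldol
Product: 28 12‑acetate
Conditions: Ac2O, pyridine, DMAP (cat.), CH2Cl2, 0 °C
Reagents that add atoms: acetic anhydride, CC(=O)OC(C)=O
Why: Acetylation of the only free hydroxyl, run cold and short to avoid β‑elimination of the β‑acetoxy ketone.

Step 21
Reactants: 28 acetate
Product: 29 6β‑alcohol (14‑oxo, 9α‑OTBS)
Conditions: DDQ, CH2Cl2/pH 7 buffer, 0 °C
Reagents that add atoms: none
Why: Oxidative cleavage of the 4‑methoxybenzyl ether by DDQ frees the 6‑OH while the silyl ether, acetate and enone stay.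

Step 22
Reactants: 29 enone
Product: 30 (14R)‑alcohol, 9‑O‑TBS ether of the target
Conditions: (S)‑2‑methyl‑CBS‑oxazaborolidine (0.5 equiv), catecholborane (3 equiv), toluene, −78 °C
Reagents that add atoms: none
Why: Corey–Bakshi–Shibata reduction: with the isopropenyl group as the large substituent the (S)‑catalyst should give the (R)‑allylic alcohol at C14 independently of the remote centres, and catecholborane does not hydroborate the alkenes at −78 °C.

Step 23
Reactants: 30 silyl ether
Product: 31 CNP0281601.4 (target)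
Conditions: HF·pyridine, pyridine, THF, 0 °C to rt
Reagents that add atoms: none
Why: Fluoride cleavage of the allylic silyl ether under buffered, non‑basic conditions leaves the acetate in place and avoids 1,3‑acyl migration.

**Compound list**

1 | cyclohepta‑1,3‑diene | C1=CC=CCCC1 | starting material
2 | 6,7‑dioxabicyclo[3.2.2]non‑8‑ene (meso) | C1C[C@H]2C=C[C@@H](C1)OO2 | intermediate
3 | (R)‑4‑hydroxycyclohept‑2‑en‑1‑one | C1CC[C@@H](O)C=CC1=O | intermediate
4 | (R)‑4‑[(tert‑butyldimethylsilyl)oxy]cyclohept‑2‑en‑1‑one | C1CC[C@@H](O[Si](C)(C)C(C)(C)C)C=CC1=O | intermediate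
5 | 6‑[(tert‑butyldimethylsilyl)oxy]bicyclo[5.1.0]octan‑2‑one, cyclopropane trans to OTBS | C1CC[C@@H](O[Si](C)(C)C(C)(C)C)[C@@H]2C[C@@H]2C1=O | intermediate
6 | 2,2‑dimethyl ketal of 5 | C1CC[C@@H](O[Si](C)(C)C(C)(C)C)[C@@H]2C[C@@H]2C1(OC)OC | intermediate
7 | (R)‑but‑3‑yn‑2‑ol | C[C@@H](O)C#C | starting material
8 | (R)‑pent‑3‑yn‑2‑ol | C[C@@H](O)C#CC | intermediate
9 | (R,Z)‑pent‑3‑en‑2‑ol | C[C@@H](O)/C=C\C | intermediate
10 | C6=C7 enol ether of 5 with (R,Z)‑pent‑3‑en‑2‑ol | C1CC[C@@H](O[Si](C)(C)C(C)(C)C)[C@@H]2C[C@@H]2C(O[C@H](C)/C=C\C)=1 | intermediate (not isolated)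
11 | 7β‑[(2R,3E)‑pent‑3‑en‑2‑yl] cyclopropyl ketone | C/C=C/[C@@H](C)[C@H]1CC[C@@H](O[Si](C)(C)C(C)(C)C)[C@@H]2C[C@@H]2C1=O | intermediate
12 | 7β‑[(2S)‑1‑oxopropan‑2‑yl] cyclopropyl ketone (C12 aldehyde) | O=C[C@@H](C)[C@H]1CC[C@@H](O[Si](C)(C)C(C)(C)C)[C@@H]2C[C@@H]2C1=O | intermediate (not isolated)
13 | 7β‑[(2S)‑1,1‑dimethoxypropan‑2‑yl] cyclopropyl ketone | COC(OC)[C@@H](C)[C@H]1CC[C@@H](O[Si](C)(C)C(C)(C)C)[C@@H]2C[C@@H]2C1=O | intermediate
14 | propyne | CC#C | starting material
15 | cis‑fused 6‑oxo‑Δ3‑hydroazulene, 10β‑OTBS, C12 acetal | COC(OC)[C@@H](C)[C@H]1CC[C@@H](O[Si](C)(C)C(C)(C)C)[C@@H]2CC=C(C)[C@@H]2C1=O | intermediate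
16 | 6β‑alcohol of 15 | COC(OC)[C@@H](C)[C@H]1CC[C@@H](O[Si](C)(C)C(C)(C)C)[C@@H]2CC=C(C)[C@@H]2[C@H]1O | intermediate
17 | 6β‑(4‑methoxybenzyl) ether, 10β‑OTBS | COC(OC)[C@@H](C)[C@H]1CC[C@@H](O[Si](C)(C)C(C)(C)C)[C@@H]2CC=C(C)[C@@H]2[C@H]1OCc3ccc(OC)cc3 | intermediate
18 | 10β‑alcohol, 6β‑OPMB | COC(OC)[C@@H](C)[C@H]1CC[C@@H](O)[C@@H]2CC=C(C)[C@@H]2[C@H]1OCc3ccc(OC)cc3 | intermediate
19 | cis‑fused 10‑ketone | COC(OC)[C@@H](C)[C@H]1CCC(=O)[C@@H]2CC=C(C)[C@@H]2[C@H]1OCc3ccc(OC)cc3 | intermediate (not isolated)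
20 | trans‑fused 10‑ketone (H‑1 α, H‑5 β) | COC(OC)[C@@H](C)[C@H]1CCC(=O)[C@H]2CC=C(C)[C@@H]2[C@H]1OCc3ccc(OC)cc3 | intermediate
21 | potassium 9α‑alkoxide of the 9‑hydroxy‑10‑ketone | COC(OC)[C@@H](C)[C@H]1C[C@H]([O-])C(=O)[C@H]2CC=C(C)[C@@H]2[C@H]1OCc3ccc(OC)cc3.[K+] | intermediate (not isolated)
22 | 9α‑OTBS 10‑ketone | COC(OC)[C@@H](C)[C@H]1C[C@H](O[Si](C)(C)C(C)(C)C)C(=O)[C@H]2CC=C(C)[C@@H]2[C@H]1OCc3ccc(OC)cc3 | intermediate
23 | 10(18)‑methylidene acetal | COC(OC)[C@@H](C)[C@H]1C[C@H](O[Si](C)(C)C(C)(C)C)C(=C)[C@H]2CC=C(C)[C@@H]2[C@H]1OCc3ccc(OC)cc3 | intermediate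
24 | C12 aldehyde | O=C[C@@H](C)[C@H]1C[C@H](O[Si](C)(C)C(C)(C)C)C(=C)[C@H]2CC=C(C)[C@@H]2[C@H]1OCc3ccc(OC)cc3 | intermediate
25 | 3‑methylbut‑3‑en‑2‑one | CC(=O)C(C)=C | starting material
26 | 3‑methyl‑2‑(trimethylsilyloxy)buta‑1,3‑diene | C=C(O[Si](C)(C)C)C(C)=C | intermediate
27 | (12S)‑12‑hydroxy‑14‑oxo enone | C=C(C)C(=O)C[C@H](O)[C@@H](C)[C@H]1C[C@H](O[Si](C)(C)C(C)(C)C)C(=C)[C@H]2CC=C(C)[C@@H]2[C@H]1OCc3ccc(OC)cc3 | intermediate
28 | 12‑acetate of 27 | C=C(C)C(=O)C[C@H](OC(C)=O)[C@@H](C)[C@H]1C[C@H](O[Si](C)(C)C(C)(C)C)C(=C)[C@H]2CC=C(C)[C@@H]2[C@H]1OCc3ccc(OC)cc3 | intermediate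
29 | 6β‑alcohol, 14‑oxo, 9α‑OTBS | C=C(C)C(=O)C[C@H](OC(C)=O)[C@@H](C)[C@H]1C[C@H](O[Si](C)(C)C(C)(C)C)C(=C)[C@H]2CC=C(C)[C@@H]2[C@H]1O | intermediate
30 | 9‑O‑TBS ether of the target | C=C(C)[C@H](O)C[C@H](OC(C)=O)[C@@H](C)[C@H]1C[C@H](O[Si](C)(C)C(C)(C)C)C(=C)[C@H]2CC=C(C)[C@@H]2[C@H]1O | intermediate
31 | CNP0281601.4, (1S,5R,6S,7R,9S,11S,12S,14R) | C=C(C)[C@H](O)C[C@H](OC(C)=O)[C@@H](C)[C@H]1C[C@H](O)C(=C)[C@H]2CC=C(C)[C@@H]2[C@H]1O | target

**Count**

Total steps: 23. Longest linear sequence: 20 (steps 1–5, 8–17, 19–23).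

**Steps most likely to fail**

Step 10. The primary C2 radical may be trapped too slowly by the unactivated alkyne, so that catalyst decay or hydrogen‑atom transfer to the radical wins. The fallback sets out from 13 and comes back at 15. 13 is coupled under the same samarium conditions with ethynyltrimethylsilane, whose silicon stabilises the vinyl radical and speeds the addition, giving the 4‑(trimethylsilyl)cyclopentene F1. Iododesilylation with N‑iodosuccinimide gives the vinyl iodide F2 with retention. Negishi coupling with MeZnCl and Pd(PPh3)4 then installs C20 and gives 15.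

Step 11. Facial selectivity may be poor: the cis‑fused cyclopentene shields the α face, so hydride may instead add from the β face and give the 6α‑alcohol. The fallback sets out from 15 and comes back at 16. 15 is reduced deliberately with the small reagent NaBH4/CeCl3 to the 6α‑alcohol F3. Mitsunobu esterification with 4‑nitrobenzoic acid (PPh3, DIAD) inverts C6 and gives the 6β‑4‑nitrobenzoate F4. Methanolysis (K2CO3, MeOH) gives 16.

Step 8. A competing boat transition state may erode the C7/C11 relationship, or the cyclopropyl ketal may open under hot acid. The fallback sets out from 5 and comes back at 13. The barium enolate of 5 is allylated with methyl (E)‑but‑2‑enyl carbonate under [Ir(cod)Cl]2 and a chiral phosphoramidite (branched‑selective), giving the 7β‑[(R)‑but‑3‑en‑2‑yl] ketone F5 with C11 set by the catalyst. C7, being α to the ketone, can be equilibrated with DBU if needed. Ozonolysis and acetalisation as in step 9 give 13.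

**Further compounds**

F1 | step 10 | 4‑(trimethylsilyl) analogue of 15 (C4–SiMe3 in place of C4–CH3) | COC(OC)[C@@H](C)[C@H]1CC[C@@H](O[Si](C)(C)C(C)(C)C)[C@@H]2CC=C([Si](C)(C)C)[C@@H]2C1=O
F2 | step 10 | 4‑iodo analogue of 15 | COC(OC)[C@@H](C)[C@H]1CC[C@@H](O[Si](C)(C)C(C)(C)C)[C@@H]2CC=C(I)[C@@H]2C1=O
F3 | step 11 | 6α‑alcohol (C6 epimer of 16) | COC(OC)[C@@H](C)[C@H]1CC[C@@H](O[Si](C)(C)C(C)(C)C)[C@@H]2CC=C(C)[C@@H]2[C@@H]1O
F4 | step 11 | 6β‑(4‑nitrobenzoate) of 16 | COC(OC)[C@@H](C)[C@H]1CC[C@@H](O[Si](C)(C)C(C)(C)C)[C@@H]2CC=C(C)[C@@H]2[C@H]1OC(=O)c3ccc(cc3)[N+](=O)[O-]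
F5 | step 8 | 7β‑[(R)‑but‑3‑en‑2‑yl] cyclopropyl ketone | C=C[C@@H](C)[C@H]1CC[C@@H](O[Si](C)(C)C(C)(C)C)[C@@H]2C[C@@H]2C1=O
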